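**Strategy.** Numbered as a cyclohexyl acetate, the target ring carries its acetoxy carbon C1 and its methylidene carbon C4 in a 1,4 relationship, linked on one side by the C5–C6 ethano bridge. The route disconnects that C5–C6 bond. It is formed when a 2,5-dimethylidene oxane is ionised at its allylic C–O bond and the enol ether CH2 recombines with an allyl terminus; one operation thus turns the pyran into the 4-methylidenecyclohexanone, with the gem-dimethyl carbon and the side-chain stereocentre already in place. The precursor is a (4S)-4-(silyloxymethyl)-3,3-dimethyl-2,5-dimethylideneoxane, made by methylenation of the matching δ-lactone; its stereocentre comes from an organocatalytic Mukaiyama–Michael addition.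

Key step: step 7

Remark (labels): O1–C6 refer to the oxane ring of 10 and 11; C1–C6 refer to the cyclohexane ring of 12–17 (C1 oxygenated, C2 gem-dimethyl, C3 side chain, C4 methylidene).

Remark (assumption): the facial selectivity of step 3 is taken to follow the usual shielding model of the imidazolidinone (benzyl arm over one face of the (E)-iminium ion), which calls for the (2R,5R) catalyst to give the (S) centre.

Remark (design): the side-chain oxygen is carried as a tert-butyldiphenylsilyl ether. A benzyl-type ether would be the strongest donor towards the aluminium promoter of step 7 and could itself ionise or trap the allyl cation.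

**Step 1**
Reactants: 1 prop-2-en-1-ol (allyl alcohol)
Product: 2 tert-butyl(diphenyl)(prop-2-en-1-yloxy)silane
Conditions: TBDPSCl, imidazole, DMF, 0 °C → rt
Reagents that add atoms: tert-butyl(chloro)diphenylsilane (TBDPSCl), CC(C)(C)[Si](Cl)(c1ccccc1)c1ccccc1
Why: Imidazole-mediated silylation of a primary alcohol (silyl ether formation) is routine, and the bulky silyl group is chosen because it should survive every later step and makes the side-chain oxygen a poor donor; no stereocentre is involved.

**Step 2**
Reactants: 2 tert-butyl(diphenyl)(prop-2-en-1-yloxy)silane; 3 (2E)-but-2-enal (crotonaldehyde)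
Product: 4 (2E)-4-[(tert-butyldiphenylsilyl)oxy]but-2-enal
Conditions: Hoveyda–Grubbs II (3 mol%), crotonaldehyde (4 equiv), CH2Cl2, 40 °C
Reagents that add atoms: none
Why: Olefin cross-metathesis of the terminal allyl ether with excess crotonaldehyde on a second-generation ruthenium carbene releases propene and should deliver the conjugated enal under thermodynamic control as the (E) isomer.

**Step 3**
Reactants: 4 (2E)-4-[(tert-butyldiphenylsilyl)oxy]but-2-enal; 5 [(1-methoxy-2-methylprop-1-en-1-yl)oxy]trimethylsilane (silyl ketene acetal of methyl isobutyrate)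
Product: 6 methyl (3S)-3-{[(tert-butyldiphenylsilyl)oxy]methyl}-2,2-dimethyl-5-oxopentanoate
Conditions: (2R,5R)-5-benzyl-2-tert-butyl-3-methylimidazolidin-4-one·2,4-dinitrobenzoic acid (20 mol%), 5 (2.5 equiv), H2O (2 equiv), CH2Cl2, −60 °C
Reagents that add atoms: none
Why: Organocatalytic Mukaiyama–Michael addition under iminium activation: the imidazolidinone condenses with 4 to the (E)-iminium ion, whose benzyl arm covers one face of the β-carbon, so the carbon terminus of 5 adds 1,4 to the open face and sets the (S) centre, this catalysis being known to tolerate fully substituted silyl nucleophiles that create a quaternary carbon.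

**Step 4**
Reactants: 6 methyl (3S)-3-{[(tert-butyldiphenylsilyl)oxy]methyl}-2,2-dimethyl-5-oxopentanoate; 7 formaldehyde
Product: 8 methyl (3S)-3-{[(tert-butyldiphenylsilyl)oxy]methyl}-4-formyl-2,2-dimethylpent-4-enoate
Conditions: 37% aq. CH2O, pyrrolidine (10 mol%), EtCO2H (10 mol%), iPrOH, 45 °C
Reagents that add atoms: none
Why: Amine/acid-catalysed α-methylenation of an aldehyde (Mannich condensation with formaldehyde, then elimination of the amine) acts at the only enolisable CH2, the hindered ester and the silyl ether are inert, and the stereocentre is not part of the enamine.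

**Step 5**
Reactants: 8 methyl (3S)-3-{[(tert-butyldiphenylsilyl)oxy]methyl}-4-formyl-2,2-dimethylpent-4-enoate
Product: 10 (4S)-4-{[(tert-butyldiphenylsilyl)oxy]methyl}-3,3-dimethyl-5-methylideneoxan-2-one, via open-chain hydroxy ester 9 (not isolated)
Conditions: NaBH4, CeCl3·7H2O, MeOH, −20 °C; then PPTS (cat.), PhMe, 60 °C
Reagents that add atoms: none
Why: Luche 1,2-reduction of the enal gives allylic alcohol 9, whose hydroxyl is the only free one (the other oxygen is silylated, so no γ-lactone can form) and which should close onto the methyl ester by acid-catalysed lactonisation helped by the gem-dimethyl group; the stereocentre is untouched.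

**Step 6**
Reactants: 10 (4S)-4-{[(tert-butyldiphenylsilyl)oxy]methyl}-3,3-dimethyl-5-methylideneoxan-2-one
Product: 11 (4S)-4-{[(tert-butyldiphenylsilyl)oxy]methyl}-3,3-dimethyl-2,5-dimethylideneoxane
Conditions: Cp2TiMe2 (3 equiv), PhMe, 70 °C, dark; filtration through basic alumina
Reagents that add atoms: dimethyltitanocene (Petasis reagent), C[Ti](C)(C1C=CC=C1)C1C=CC=C1
Why: Petasis methylenation (carbonyl olefination by titanocene methylidene through an oxatitanacyclobutane) converts lactones into exocyclic enol ethers under neutral conditions, and because C3 is quaternary the new double bond cannot move into the ring.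

**Step 7**
Reactants: 11 (4S)-4-{[(tert-butyldiphenylsilyl)oxy]methyl}-3,3-dimethyl-2,5-dimethylideneoxane
Product: 12 (3S)-3-{[(tert-butyldiphenylsilyl)oxy]methyl}-2,2-dimethyl-4-methylidenecyclohexan-1-one
Conditions: MABR (2.2 equiv, made in situ from Me3Al and 4-bromo-2,6-di-tert-butylphenol), CH2Cl2, −78 → −20 °C; aq. Rochelle salt
Reagents that add atoms: none
Why: Proposed new method: the aluminium aryloxide binds the ring oxygen O1 (the silyl ether oxygen is shielded) and weakens the allylic C6–O1 bond, so that heterolysis gives a tight ion pair of an aluminium enolate of the tert-alkyl methyl ketone and a 2-substituted allyl cation held together by the C3–C4 bridge, and the enolate carbon then bonds to either of the two equivalent CH2 termini (a charge-accelerated boat-like [3,3] shift is the concerted limit and gives the same product). The closest known reaction types are the organoaluminium-promoted aliphatic Claisen rearrangement of allyl vinyl ethers and the aluminium-mediated Ferrier-type carbocyclisation of cyclic enol ethers, which ionise and recombine at carbon in the same way but through an oxocarbenium ion rather than an allyl cation. The one new ring, the cyclohexanone, closes in a 6-(enolendo) mode on the enolate side and onto the terminus of an allyl unit whose central carbon C5 lies inside the new ring (6-endo in the SN2′ sense), so the other terminus is left as the exocyclic methylene. No stereocentre is formed, and C4 of 11 is neither ionised nor enolisable, so it carries its configuration into C3 of 12. The selectivity needed is recombination at carbon rather than oxygen: O-attack at either terminus only returns 11, whereas C–C bond formation is made irreversible by the new C=O bond, only one enolate is possible because C3 is quaternary, and the allyl cation has no hydrogen placed for elimination.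

**Step 8**
Reactants: 12 (3S)-3-{[(tert-butyldiphenylsilyl)oxy]methyl}-2,2-dimethyl-4-methylidenecyclohexan-1-one
Product: 13 (1R,3S)-3-{[(tert-butyldiphenylsilyl)oxy]methyl}-2,2-dimethyl-4-methylidenecyclohexan-1-ol
Conditions: NaBH4, MeOH, 0 °C
Reagents that add atoms: none
Why: Borohydride reduction of a cyclohexanone: the small hydride should attack from the face opposite the C3 side chain (axial attack on the chair with that group equatorial, the equatorial path being hindered by the axial C2 methyl), giving the equatorial alcohol cis to the side chain, i.e. the (1R) centre by substrate control.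

**Step 9**
Reactants: 13 (1R,3S)-3-{[(tert-butyldiphenylsilyl)oxy]methyl}-2,2-dimethyl-4-methylidenecyclohexan-1-ol
Product: 14 (1R,3S)-3-{[(tert-butyldiphenylsilyl)oxy]methyl}-2,2-dimethyl-4-methylidenecyclohexyl acetate
Conditions: Ac2O, pyridine, DMAP (cat.), CH2Cl2, rt
Reagents that add atoms: acetic anhydride, CC(=O)OC(C)=O
Why: DMAP-catalysed acetylation of the equatorial secondary alcohol proceeds with retention at carbon and touches neither the silyl ether nor the alkene.

**Step 10**
Reactants: 14 (1R,3S)-3-{[(tert-butyldiphenylsilyl)oxy]methyl}-2,2-dimethyl-4-methylidenecyclohexyl acetate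
Product: 15 (1R,3S)-3-(hydroxymethyl)-2,2-dimethyl-4-methylidenecyclohexyl acetate
Conditions: HF·pyridine, pyridine, THF, 0 °C → rt
Reagents that add atoms: none
Why: Fluoride-driven cleavage of the silyl ether through the strong Si–F bond; buffered HF·pyridine is non-basic, so the acetate should neither hydrolyse nor migrate and the 1,1-disubstituted alkene is left alone.

**Step 11**
Reactants: 15 (1R,3S)-3-(hydroxymethyl)-2,2-dimethyl-4-methylidenecyclohexyl acetate; 16 7-hydroxy-2H-chromen-2-one (umbelliferone)
Product: 17 (1R,3S)-2,2-dimethyl-4-methylidene-3-{[(2-oxo-2H-chromen-7-yl)oxy]methyl}cyclohexyl acetate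
Conditions: PPh3, DIAD, THF, 0 °C → rt
Reagents that add atoms: none
Why: Mitsunobu etherification: the acidic 7-hydroxyl of the coumarin (pKa about 8) protonates the betaine and its phenoxide displaces the primary alkoxyphosphonium in an SN2 step at the CH2 group, so neither ring stereocentre is involved and the acetate and the coumarin lactone are stable to the neutral conditions.

**Compound list**
1 | prop-2-en-1-ol (allyl alcohol) | C=CCO | starting material
2 | tert-butyl(diphenyl)(prop-2-en-1-yloxy)silane | C=CCO[Si](C(C)(C)C)(c1ccccc1)c1ccccc1 | intermediate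
3 | (2E)-but-2-enal (crotonaldehyde) | C/C=C/C=O | starting material
4 | (2E)-4-[(tert-butyldiphenylsilyl)oxy]but-2-enal | O=C/C=C/CO[Si](C(C)(C)C)(c1ccccc1)c1ccccc1 | intermediate
5 | [(1-methoxy-2-methylprop-1-en-1-yl)oxy]trimethylsilane | COC(O[Si](C)(C)C)=C(C)C | starting material
6 | methyl (3S)-3-{[(tert-butyldiphenylsilyl)oxy]methyl}-2,2-dimethyl-5-oxopentanoate | O=CC[C@H](CO[Si](C(C)(C)C)(c1ccccc1)c1ccccc1)C(C)(C)C(=O)OC | intermediate
7 | formaldehyde | C=O | starting material
8 | methyl (3S)-3-{[(tert-butyldiphenylsilyl)oxy]methyl}-4-formyl-2,2-dimethylpent-4-enoate | C=C(C=O)[C@H](CO[Si](C(C)(C)C)(c1ccccc1)c1ccccc1)C(C)(C)C(=O)OC | intermediate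
9 | methyl (3S)-3-{[(tert-butyldiphenylsilyl)oxy]methyl}-4-(hydroxymethyl)-2,2-dimethylpent-4-enoate | C=C(CO)[C@H](CO[Si](C(C)(C)C)(c1ccccc1)c1ccccc1)C(C)(C)C(=O)OC | intermediate
10 | (4S)-4-{[(tert-butyldiphenylsilyl)oxy]methyl}-3,3-dimethyl-5-methylideneoxan-2-one | O=C1OCC(=C)[C@H](CO[Si](C(C)(C)C)(c2ccccc2)c2ccccc2)C1(C)C | intermediate
11 | (4S)-4-{[(tert-butyldiphenylsilyl)oxy]methyl}-3,3-dimethyl-2,5-dimethylideneoxane | C=C1OCC(=C)[C@H](CO[Si](C(C)(C)C)(c2ccccc2)c2ccccc2)C1(C)C | intermediate
12 | (3S)-3-{[(tert-butyldiphenylsilyl)oxy]methyl}-2,2-dimethyl-4-methylidenecyclohexan-1-one | C=C1CCC(=O)C(C)(C)[C@H]1CO[Si](C(C)(C)C)(c1ccccc1)c1ccccc1 | intermediate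
13 | (1R,3S)-3-{[(tert-butyldiphenylsilyl)oxy]methyl}-2,2-dimethyl-4-methylidenecyclohexan-1-ol | C=C1CC[C@@H](O)C(C)(C)[C@H]1CO[Si](C(C)(C)C)(c1ccccc1)c1ccccc1 | intermediate
14 | (1R,3S)-3-{[(tert-butyldiphenylsilyl)oxy]methyl}-2,2-dimethyl-4-methylidenecyclohexyl acetate | C=C1CC[C@@H](OC(C)=O)C(C)(C)[C@H]1CO[Si](C(C)(C)C)(c1ccccc1)c1ccccc1 | intermediate
15 | (1R,3S)-3-(hydroxymethyl)-2,2-dimethyl-4-methylidenecyclohexyl acetate | C=C1CC[C@@H](OC(C)=O)C(C)(C)[C@H]1CO | intermediate
16 | 7-hydroxy-2H-chromen-2-one (umbelliferone) | O=c1ccc2ccc(O)cc2o1 | starting material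
17 | (1R,3S)-2,2-dimethyl-4-methylidene-3-{[(2-oxo-2H-chromen-7-yl)oxy]methyl}cyclohexyl acetate | C=C1CC[C@@H](OC(C)=O)C(C)(C)[C@H]1COc1ccc2ccc(=O)oc2c1 | target

**Step count.** Total: 11 steps. Longest linear sequence: 11 steps (1 → 17).

**Steps most likely to fail**

Step 7. The promoter may fail to ionise the hindered ring C–O bond, or the allyl cation may be captured intermolecularly and oligomerise instead of recombining at the enolate carbon. The fallback sets out from lactone 10 and returns at ketone 12. Methyllithium (1.05 equiv, THF, −78 °C) should add once to the hindered lactone and give, after work-up, the hydroxy ketone (4S)-4-{[(tert-butyldiphenylsilyl)oxy]methyl}-5-(hydroxymethyl)-3,3-dimethylhex-5-en-2-one F1, in equilibrium with its cyclic hemiketal. Appel bromination (CBr4, PPh3, CH2Cl2, 0 °C), acting through the open-chain tautomer, should give the allylic bromide (4R)-5-(bromomethyl)-4-{[(tert-butyldiphenylsilyl)oxy]methyl}-3,3-dimethylhex-5-en-2-one F2 (the descriptor changes only through CIP priority). KHMDS (THF, −78 → 0 °C) then forms the only possible enolate, which should close the ring by 6-(enolendo)-exo-tet C-alkylation to 12. Any O-alkylated material would be 11 itself.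

Step 3. The addition may suffer from poor facial selectivity, from competing 1,2-addition, or from hydrolysis of the ketene acetal before it reacts. The fallback sets out from enal 4 (with ketene acetal 5) and returns at aldehyde 6. Luche reduction of 4 gives (2E)-4-[(tert-butyldiphenylsilyl)oxy]but-2-en-1-ol F3, and methyl chloroformate/pyridine converts it into (2E)-4-[(tert-butyldiphenylsilyl)oxy]but-2-en-1-yl methyl carbonate F4. Iridium-catalysed branched-selective asymmetric allylic alkylation with 5 ([Ir(cod)Cl]2, chiral phosphoramidite of the sense giving the (S) product, THF, rt) should give methyl (3S)-3-{[(tert-butyldiphenylsilyl)oxy]methyl}-2,2-dimethylpent-4-enoate F5. Hydroboration with 9-BBN and NaBO3 oxidation lead to methyl (3S)-3-{[(tert-butyldiphenylsilyl)oxy]methyl}-5-hydroxy-2,2-dimethylpentanoate F6, and Dess–Martin oxidation gives 6.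

Step 11. The alkoxyphosphonium ion may eliminate towards the allylic ring hydrogen (giving a diene), or the displacement at the β-branched CH2 may be too slow. The fallback sets out from alcohol 15 and returns at 17. Tf2O and 2,6-lutidine (CH2Cl2, −78 °C) give the triflate (1R,3S)-2,2-dimethyl-4-methylidene-3-{[(trifluoromethanesulfonyl)oxy]methyl}cyclohexyl acetate F7. This is displaced directly by the caesium salt of umbelliferone 16 (Cs2CO3, MeCN, 0 °C → rt) in a Williamson etherification.

**Further compounds**
F1 | step 7 | (4S)-4-{[(tert-butyldiphenylsilyl)oxy]methyl}-5-(hydroxymethyl)-3,3-dimethylhex-5-en-2-one | CC(=O)C(C)(C)[C@@H](CO[Si](C(C)(C)C)(c1ccccc1)c1ccccc1)C(=C)CO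
F2 | step 7 | (4R)-5-(bromomethyl)-4-{[(tert-butyldiphenylsilyl)oxy]methyl}-3,3-dimethylhex-5-en-2-one | CC(=O)C(C)(C)[C@@H](CO[Si](C(C)(C)C)(c1ccccc1)c1ccccc1)C(=C)CBr
F3 | step 3 | (2E)-4-[(tert-butyldiphenylsilyl)oxy]but-2-en-1-ol | OC/C=C/CO[Si](C(C)(C)C)(c1ccccc1)c1ccccc1
F4 | step 3 | (2E)-4-[(tert-butyldiphenylsilyl)oxy]but-2-en-1-yl methyl carbonate | COC(=O)OC/C=C/CO[Si](C(C)(C)C)(c1ccccc1)c1ccccc1
F5 | step 3 | methyl (3S)-3-{[(tert-butyldiphenylsilyl)oxy]methyl}-2,2-dimethylpent-4-enoate | C=C[C@H](CO[Si](C(C)(C)C)(c1ccccc1)c1ccccc1)C(C)(C)C(=O)OC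
F6 | step 3 | methyl (3S)-3-{[(tert-butyldiphenylsilyl)oxy]methyl}-5-hydroxy-2,2-dimethylpentanoate | OCC[C@H](CO[Si](C(C)(C)C)(c1ccccc1)c1ccccc1)C(C)(C)C(=O)OC
F7 | step 11 | (1R,3S)-2,2-dimethyl-4-methylidene-3-{[(trifluoromethanesulfonyl)oxy]methyl}cyclohexyl acetate | C=C1CC[C@@H](OC(C)=O)C(C)(C)[C@H]1COS(=O)(=O)C(F)(F)F
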